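A direct plan would take ring B from 2,6-dimethyl-1,4-benzoquinone A1 and close ring A by a catalytic enantioselective Diels–Alder reaction with 4-methylpenta-1,3-diene A2.
It would then rework the cis-fused ene-dione adduct A3 into the trans-fused 6-silyloxy-7-ene C11 tetrazolyl sulfone A4 and add C12–C16 by Julia–Kocienski olefination.
Its weakest steps would be:
(a) the ring-closing cycloaddition: the diene terminus that must bond to C5 carries a cis-methyl group, so reactivity, regiochemistry and C10 would all hang on a poorly reactive partner;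
(b) the reworking of ring B: some ten steps (reduce, add a methyl carbinol, re-oxidise, epimerise C5, reduce, dehydrate, hydroborate) that only move oxygen and one carbon around an existing ring, with C5 left to an equilibrium and C9 to the face of a hydroboration;
(c) the SeO2 oxidation of the C17 methyl group on the late sulfone, where the activated C9–H and over-oxidation would compete on precious material.

The new route cuts C11=C12 (Julia–Kocienski), then C5–C10 and C8–C9 in one operation, then C4–C5 (tert-alkylation of a silyl dienol ether).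
Ring B is a masked 4-substituted cyclohex-2-enone: the C6 oxygen lies between C5–H and C7=C8, C17 sits on C8 and C11 on C9. It is therefore the [4+2] adduct of a 2-silyloxy diene C5=C6–C7=C8 and a C9=C10 enoyl group, and ring A is only the C1–C4 tether between C5 and C10.
(2E)-Geranic acid supplies C1–C4, C9–C11, C18–C20 and the alkene geometry that places C11 cis to C20; an oxazolidinone on C11 sets C10.
Rings A and B arise together from an open chain, so no quinone and no sluggish intermolecular diene are needed. Ring B is born with oxygen on C6, C17–O and C11 in place, so the carbinol/dehydration/hydroboration detour and the SeO2 step do not occur; C8 is erased and C5 equilibrated.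

Key step: step 6

Remarks on the chemistry:
- Locants C1–C20 are those of the labdane skeleton; the bicyclic C15 intermediates are named as 12,13,14,15,16-pentanorlabdanes.
- (2E)-Geranic acid is taken as the geometrically pure acid.
- Adduct 11 is drawn as the endo isomer; its C5 and C8 epimers would be carried along, because step 8 erases C8 and equilibrates C5.

Step 1
Reactants: 1 (2E)-geranic acid; 2 (R)-4-benzyl-1,3-oxazolidin-2-one
Product: 3 (R)-4-benzyl-3-[(2E)-3,7-dimethylocta-2,6-dienoyl]-1,3-oxazolidin-2-one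
Conditions: t-BuCOCl, Et3N, THF, −20 °C; then LiCl, 2, −20 °C → rt
Reagents that add atoms: none
Why: Mixed-anhydride N-acylation of the oxazolidinone (pivaloyl chloride, LiCl/Et3N), which should acylate nitrogen without touching the (E)-C9=C10 bond; no stereocentre is formed.

Step 2
Reactants: 3 (R)-4-benzyl-3-[(2E)-3,7-dimethylocta-2,6-dienoyl]-1,3-oxazolidin-2-one
Product: 4 (R)-4-benzyl-3-[(2E)-7-chloro-3,7-dimethyloct-2-enoyl]-1,3-oxazolidin-2-one
Conditions: HCl (gas, dry), CH2Cl2, −78 → −30 °C
Reagents that add atoms: hydrogen chloride, Cl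
Why: Markovnikov hydrochlorination: only the electron-rich trisubstituted alkene is protonated (to the tertiary centre that becomes C4), while the enoyl C9=C10 bond is deactivated by the imide; no stereocentre is formed.

Step 3
Reactants: 5 (tert-butyldimethylsilyloxy)acetaldehyde; 6 1-(triphenylphosphoranylidene)propan-2-one
Product: 7 (3E)-5-(tert-butyldimethylsilyloxy)pent-3-en-2-one
Conditions: CH2Cl2, rt → 40 °C
Reagents that add atoms: none
Why: Wittig olefination with a stabilised acyl ylide, which should give the (E)-enone that supplies C5, C6, C7, C8 and C17.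

Step 4
Reactants: 7 (3E)-5-(tert-butyldimethylsilyloxy)pent-3-en-2-one
Product: 8 tert-butyldimethyl{[(2E)-4-(trimethylsilyloxy)penta-2,4-dien-1-yl]oxy}silane
Conditions: LiN(i-Pr)2, THF, −78 °C; Me3SiCl, −78 → 0 °C; pentane, filtration
Reagents that add atoms: chlorotrimethylsilane, C[Si](C)(C)Cl
Why: Kinetic deprotonation of the α′-methyl group and O-silylation give the cross-conjugated 2-silyloxy diene (standard preparation of 2-silyloxy-1,3-dienes from enones); the CH2 terminus is the future C5.

Step 5
Reactants: 4 (R)-4-benzyl-3-[(2E)-7-chloro-3,7-dimethyloct-2-enoyl]-1,3-oxazolidin-2-one; 8 tert-butyldimethyl{[(2E)-4-(trimethylsilyloxy)penta-2,4-dien-1-yl]oxy}silane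
Product: 9 (R)-4-benzyl-3-[(2E,10E)-12-(tert-butyldimethylsilyloxy)-3,7,7-trimethyl-9-oxododeca-2,10-dienoyl]-1,3-oxazolidin-2-one
Conditions: TiCl4 (2.2 equiv), CH2Cl2, −78 → −50 °C
Reagents that add atoms: none
Why: Reetz α-tert-alkylation of a silyl enol ether: TiCl4 ionises the tertiary chloride and the CH2 terminus of the silyloxy diene captures the cation, which makes quaternary C4 and the C4–C5 bond; at −78 °C the hindered β,β-disubstituted enoyl imide should not compete as an acceptor, and no stereocentre is formed.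

Step 6
Reactants: 9 (R)-4-benzyl-3-[(2E,10E)-12-(tert-butyldimethylsilyloxy)-3,7,7-trimethyl-9-oxododeca-2,10-dienoyl]-1,3-oxazolidin-2-one
Product: 11 endo imide adduct (R)-4-benzyl-3-[(5R,8R,9R,10R)-6,17-bis(tert-butyldimethylsilyloxy)-12,13,14,15,16-pentanorlabd-6-en-11-oyl]-1,3-oxazolidin-2-one, via silyloxy triene 10 (not isolated)
Conditions: t-BuMe2SiOTf (1.2 equiv), Et3N (1.5 equiv), CH2Cl2, −78 → 0 °C; pentane, filtration, concentration; Me2AlCl (1.5 equiv), CH2Cl2, −40 → −10 °C
Reagents that add atoms: tert-butyldimethylsilyl triflate, CC(C)(C)[Si](C)(C)OS(=O)(=O)C(F)(F)F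
Why: Proposed new method: soft enolisation toward C5 gives the (Z)-2-silyloxy diene 10, and Me2AlCl then chelates both imide carbonyls (s-cis enoyl group on a cationic aluminium centre), so that C5, the nucleophilic diene terminus, bonds to the β-carbon C10 and C8 to C9 in a concerted but strongly asynchronous [4+2] cycloaddition (at the limit a Mukaiyama–Michael addition followed by collapse of the aluminium enolate onto the silyloxyallyl cation). The closest known reaction types are the Me2AlCl-promoted intramolecular Diels–Alder reaction of (E)-trienoyl oxazolidinones, Lewis-acid cycloadditions of 2-silyloxy dienes and the intramolecular double Michael reaction of enone-enoates; new is the β,β-disubstituted dienophile carbon, which makes C10 quaternary. Ring A closes as a six-membered carbocycle through the C1–C4 tether when C5–C10 forms (6-exo in the stepwise picture), and ring B by the [4π+2π] annulation itself. C10 is set by the auxiliary, whose benzyl group covers the Re face of C10 in the chelate so that C5 adds to the Si face; C9 follows from suprafacial addition to the (E)-alkene (C11 cis to C20); C5 and C8 are drawn for the endo mode but need no control, since C8 becomes sp2 and C5 is equilibrated in step 8. Regioselectivity is secured by matched polarity (enol-ether terminus C5 to the β-carbon C10, so that the silyloxy carbon ends para to C9), site selectivity by the length of the tether, and reactivity by the electron-rich diene, the intramolecular setting and the gem-dimethyl group on C4.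

Step 7
Reactants: 11 endo imide adduct
Product: 12 (5R,8S,9R,10S)-6,17-bis(tert-butyldimethylsilyloxy)-12,13,14,15,16-pentanorlabd-6-en-11-ol
Conditions: LiBH4 (2 equiv), MeOH (1.1 equiv), THF, 0 °C → rt
Reagents that add atoms: none
Why: Reductive cleavage of the N-acyl oxazolidinone gives the C11 alcohol and returns the auxiliary; it is placed before the enone is unveiled so that C9–H is never α to a carbonyl and γ to an enone at the same time (a situation in which 9-epimers of drim-7-enes can be favoured), and the silyl enol ether is inert to borohydride.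

Step 8
Reactants: 12 (5R,8S,9R,10S)-6,17-bis(tert-butyldimethylsilyloxy)-12,13,14,15,16-pentanorlabd-6-en-11-ol
Product: 13 (5R,9S,10S)-17-(tert-butyldimethylsilyloxy)-11-hydroxy-12,13,14,15,16-pentanorlabd-7-en-6-one
Conditions: Pd(OAc)2 (1.1 equiv), MeCN, rt; filtration, concentration; NaOMe (0.2 equiv), MeOH, 0 °C → rt
Reagents that add atoms: none
Why: Saegusa–Ito oxidation: the palladium enolate at C7 can lose a β-hydrogen only from C8 (C4 is quaternary), which gives the C7=C8 enone and erases C8, and methoxide then equilibrates C5 through the α′-enolate to the trans fusion (H-5 anti to C20) that 7-en-6-one labdanes with a saturated C9 substituent keep under methoxide.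

Step 9
Reactants: 13 (5R,9S,10S)-17-(tert-butyldimethylsilyloxy)-11-hydroxy-12,13,14,15,16-pentanorlabd-7-en-6-one
Product: 14 (5R,6S,9S,10S)-17-(tert-butyldimethylsilyloxy)-12,13,14,15,16-pentanorlabd-7-ene-6,11-diol
Conditions: NaBH4, CeCl3·7H2O, MeOH, −78 °C
Reagents that add atoms: none
Why: Luche 1,2-reduction: the face of the C6 carbonyl syn to C20 is closed by the axial methyl groups on C10 and C4, so hydride arrives anti to them and gives the axial (6S) alcohol.

Step 10
Reactants: 14 (5R,6S,9S,10S)-17-(tert-butyldimethylsilyloxy)-12,13,14,15,16-pentanorlabd-7-ene-6,11-diol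
Product: 15 (5R,6S,9S,10R)-17-(tert-butyldimethylsilyloxy)-6-hydroxy-12,13,14,15,16-pentanorlabd-7-en-11-al
Conditions: TEMPO (0.1 equiv), PhI(OAc)2 (1.1 equiv), CH2Cl2, rt
Reagents that add atoms: none
Why: Oxoammonium oxidation, selective for the primary alcohol over the axial secondary 6-hydroxyl that the methyl groups on C4 and C10 shield; the neutral medium should leave C9 untouched.

Step 11
Reactants: 16 (R)-2-methylglycidol
Product: 17 (S)-5-{[(2-methyloxiran-2-yl)methyl]sulfanyl}-1-phenyl-1H-tetrazole
Conditions: 1-phenyl-1H-tetrazole-5-thiol, PPh3, DIAD, THF, 0 °C → rt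
Reagents that add atoms: 1-phenyl-1H-tetrazole-5-thiol, Sc1nnnn1-c1ccccc1
Why: Mitsunobu thioetherification of the primary alcohol: the SN2 step is at the CH2 group, so the quaternary epoxide carbon (future C13) keeps its configuration (the descriptor changes only through the priority rules).

Step 12
Reactants: 17 (S)-5-{[(2-methyloxiran-2-yl)methyl]sulfanyl}-1-phenyl-1H-tetrazole
Product: 18 (S)-2-methyl-1-[(1-phenyl-1H-tetrazol-5-yl)sulfanyl]but-3-en-2-ol
Conditions: Me3S+ I− (3 equiv), n-BuLi (2.9 equiv), THF, −10 °C → rt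
Reagents that add atoms: trimethylsulfonium iodide, C[S+](C)C.[I-]
Why: One-carbon homologation of a terminal epoxide to an allylic alcohol: dimethylsulfonium methylide opens the epoxide at its CH2 terminus (future C14) and loss of Me2S from the betaine makes the C14=C15 vinyl group; no bond to the stereocentre is broken.

Step 13
Reactants: 18 (S)-2-methyl-1-[(1-phenyl-1H-tetrazol-5-yl)sulfanyl]but-3-en-2-ol
Product: 19 (S)-2-methyl-1-[(1-phenyl-1H-tetrazol-5-yl)sulfonyl]but-3-en-2-ol
Conditions: (NH4)6Mo7O24·4H2O (10 mol%), 30% H2O2, EtOH, 0 °C → rt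
Reagents that add atoms: hydrogen peroxide, OO
Why: Molybdate-catalysed peroxide oxidation of the sulfide to the sulfone, which is much faster than epoxidation of the monosubstituted vinyl group.

Step 14
Reactants: 19 (S)-2-methyl-1-[(1-phenyl-1H-tetrazol-5-yl)sulfonyl]but-3-en-2-ol
Product: 20 (S)-5-{[2-methyl-2-(triethylsilyloxy)but-3-en-1-yl]sulfonyl}-1-phenyl-1H-tetrazole
Conditions: Et3SiOTf, 2,6-lutidine, CH2Cl2, −78 → 0 °C
Reagents that add atoms: triethylsilyl triflate, CC[Si](CC)(CC)OS(=O)(=O)C(F)(F)F
Why: Silylation of the tertiary alcohol with a silyl triflate and lutidine, needed because the olefination uses a strong base and a free β-alkoxide would fragment; the conditions are too mild to ionise the allylic carbinol.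

Step 15
Reactants: 15 (5R,6S,9S,10R)-17-(tert-butyldimethylsilyloxy)-6-hydroxy-12,13,14,15,16-pentanorlabd-7-en-11-al; 20 (S)-5-{[2-methyl-2-(triethylsilyloxy)but-3-en-1-yl]sulfonyl}-1-phenyl-1H-tetrazole
Product: 21 (5R,6S,9S,10S,13S,11E)-17-(tert-butyldimethylsilyloxy)-13-(triethylsilyloxy)labda-7,11,14-trien-6-ol
Conditions: KN(SiMe3)2 (2.3 equiv) added to 15 and 20 (1.3 equiv), DME, −60 °C → rt
Reagents that add atoms: none
Why: Julia–Kocienski olefination under Barbier conditions: the first equivalent of base makes the inert C6 alkoxide, the metallated sulfone is trapped by the aldehyde before it can lose silanolate, and Smiles rearrangement with anti-periplanar loss of SO2 and tetrazolate forms C11=C12, for which the potassium counter-ion, DME and two branched partners should favour the E alkene.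

Step 16
Reactants: 21 (5R,6S,9S,10S,13S,11E)-17-(tert-butyldimethylsilyloxy)-13-(triethylsilyloxy)labda-7,11,14-trien-6-ol
Product: 22 (5R,6S,9S,10S,13S,11E)-6-acetoxy-17-(tert-butyldimethylsilyloxy)-13-(triethylsilyloxy)labda-7,11,14-triene
Conditions: Ac2O (3 equiv), DMAP (0.2 equiv), Et3N, CH2Cl2, rt
Reagents that add atoms: acetic anhydride, CC(=O)OC(C)=O
Why: DMAP-catalysed acetylation of the hindered axial 6-hydroxyl, the only free hydroxyl at this stage; no stereocentre is touched.

Step 17
Reactants: 22 (5R,6S,9S,10S,13S,11E)-6-acetoxy-17-(tert-butyldimethylsilyloxy)-13-(triethylsilyloxy)labda-7,11,14-triene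
Product: 23 (5R,6S,9S,10S,13S,11E)-6-acetoxylabda-7,11,14-triene-13,17-diol
Conditions: n-Bu4NF (4 equiv), AcOH (4 equiv), THF, 0 °C → rt
Reagents that add atoms: none
Why: Fluoride desilylation buffered with acetic acid removes the primary tert-butyldimethylsilyl and the tertiary triethylsilyl ether without strong acid, so the doubly allylic C13 carbinol cannot ionise, and without free alkoxide, so the 6-acetate stays in place.

Step 18
Reactants: 23 (5R,6S,9S,10S,13S,11E)-6-acetoxylabda-7,11,14-triene-13,17-diol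
Product: 24 (5R,6S,9S,10S,13S,11E)-6,17-diacetoxylabda-7,11,14-trien-13-ol (target)
Conditions: Ac2O (1.2 equiv), pyridine, CH2Cl2, 0 °C
Reagents that add atoms: acetic anhydride, CC(=O)OC(C)=O
Why: Acetylation selective by steric class: the primary allylic 17-hydroxyl is esterified, while the tertiary linalool-type 13-hydroxyl stays free.

**Compound list**
1 | (2E)-3,7-dimethylocta-2,6-dienoic acid (geranic acid) | CC(C)=CCC/C(C)=C/C(=O)O | starting material
2 | (R)-4-benzyl-1,3-oxazolidin-2-one | O=C1N[C@H](Cc2ccccc2)CO1 | starting material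
3 | (R)-4-benzyl-3-[(2E)-3,7-dimethylocta-2,6-dienoyl]-1,3-oxazolidin-2-one | CC(C)=CCC/C(C)=C/C(=O)N1[C@H](Cc2ccccc2)COC1=O | intermediate
4 | (R)-4-benzyl-3-[(2E)-7-chloro-3,7-dimethyloct-2-enoyl]-1,3-oxazolidin-2-one | CC(C)(Cl)CCC/C(C)=C/C(=O)N1[C@H](Cc2ccccc2)COC1=O | intermediate
5 | (tert-butyldimethylsilyloxy)acetaldehyde | O=CCO[Si](C)(C)C(C)(C)C | starting material
6 | 1-(triphenylphosphoranylidene)propan-2-one | CC(=O)C=P(c1ccccc1)(c1ccccc1)c1ccccc1 | starting material
7 | (3E)-5-(tert-butyldimethylsilyloxy)pent-3-en-2-one | CC(=O)/C=C/CO[Si](C)(C)C(C)(C)C | intermediate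
8 | tert-butyldimethyl{[(2E)-4-(trimethylsilyloxy)penta-2,4-dien-1-yl]oxy}silane | C=C(O[Si](C)(C)C)/C=C/CO[Si](C)(C)C(C)(C)C | intermediate
9 | (R)-4-benzyl-3-[(2E,10E)-12-(tert-butyldimethylsilyloxy)-3,7,7-trimethyl-9-oxododeca-2,10-dienoyl]-1,3-oxazolidin-2-one | CC(C)(C)[Si](C)(C)OC/C=C/C(=O)CC(C)(C)CCC/C(C)=C/C(=O)N1[C@H](Cc2ccccc2)COC1=O | intermediate
10 | (R)-4-benzyl-3-[(2E,8Z,10E)-9,12-bis(tert-butyldimethylsilyloxy)-3,7,7-trimethyldodeca-2,8,10-trienoyl]-1,3-oxazolidin-2-one (silyloxy triene, not isolated) | CC(C)(C)[Si](C)(C)OC/C=C/C(O[Si](C)(C)C(C)(C)C)=C/C(C)(C)CCC/C(C)=C/C(=O)N1[C@H](Cc2ccccc2)COC1=O | intermediate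
11 | (R)-4-benzyl-3-[(5R,8R,9R,10R)-6,17-bis(tert-butyldimethylsilyloxy)-12,13,14,15,16-pentanorlabd-6-en-11-oyl]-1,3-oxazolidin-2-one (endo adduct; C11 cis to C20, H-5 trans to C20, C17 cis to C11) | O=C(N3C(=O)OC[C@H]3Cc4ccccc4)[C@@H]1[C@H](CO[Si](C)(C)C(C)(C)C)C=C(O[Si](C)(C)C(C)(C)C)[C@@H]2C(C)(C)CCC[C@@]12C | intermediate
12 | (5R,8S,9R,10S)-6,17-bis(tert-butyldimethylsilyloxy)-12,13,14,15,16-pentanorlabd-6-en-11-ol | OC[C@@H]1[C@H](CO[Si](C)(C)C(C)(C)C)C=C(O[Si](C)(C)C(C)(C)C)[C@@H]2C(C)(C)CCC[C@@]12C | intermediate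
13 | (5R,9S,10S)-17-(tert-butyldimethylsilyloxy)-11-hydroxy-12,13,14,15,16-pentanorlabd-7-en-6-one (trans-fused) | OC[C@@H]1C(CO[Si](C)(C)C(C)(C)C)=CC(=O)[C@@H]2C(C)(C)CCC[C@@]12C | intermediate
14 | (5R,6S,9S,10S)-17-(tert-butyldimethylsilyloxy)-12,13,14,15,16-pentanorlabd-7-ene-6,11-diol (6-OH syn to C20) | OC[C@@H]1C(CO[Si](C)(C)C(C)(C)C)=C[C@H](O)[C@@H]2C(C)(C)CCC[C@@]12C | intermediate
15 | (5R,6S,9S,10R)-17-(tert-butyldimethylsilyloxy)-6-hydroxy-12,13,14,15,16-pentanorlabd-7-en-11-al | O=C[C@@H]1C(CO[Si](C)(C)C(C)(C)C)=C[C@H](O)[C@@H]2C(C)(C)CCC[C@@]12C | intermediate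
16 | (R)-2-methylglycidol, (R)-(2-methyloxiran-2-yl)methanol | C[C@]1(CO1)CO | starting material
17 | (S)-5-{[(2-methyloxiran-2-yl)methyl]sulfanyl}-1-phenyl-1H-tetrazole | C[C@]1(CO1)CSc1nnnn1-c1ccccc1 | intermediate
18 | (S)-2-methyl-1-[(1-phenyl-1H-tetrazol-5-yl)sulfanyl]but-3-en-2-ol | C=C[C@](C)(O)CSc1nnnn1-c1ccccc1 | intermediate
19 | (S)-2-methyl-1-[(1-phenyl-1H-tetrazol-5-yl)sulfonyl]but-3-en-2-ol | C=C[C@](C)(O)CS(=O)(=O)c1nnnn1-c1ccccc1 | intermediate
20 | (S)-5-{[2-methyl-2-(triethylsilyloxy)but-3-en-1-yl]sulfonyl}-1-phenyl-1H-tetrazole | C=C[C@](C)(O[Si](CC)(CC)CC)CS(=O)(=O)c1nnnn1-c1ccccc1 | intermediate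
21 | (5R,6S,9S,10S,13S,11E)-17-(tert-butyldimethylsilyloxy)-13-(triethylsilyloxy)labda-7,11,14-trien-6-ol | C=C[C@](C)(O[Si](CC)(CC)CC)/C=C/[C@@H]1C(CO[Si](C)(C)C(C)(C)C)=C[C@H](O)[C@@H]2C(C)(C)CCC[C@@]12C | intermediate
22 | (5R,6S,9S,10S,13S,11E)-6-acetoxy-17-(tert-butyldimethylsilyloxy)-13-(triethylsilyloxy)labda-7,11,14-triene | C=C[C@](C)(O[Si](CC)(CC)CC)/C=C/[C@@H]1C(CO[Si](C)(C)C(C)(C)C)=C[C@H](OC(C)=O)[C@@H]2C(C)(C)CCC[C@@]12C | intermediate
23 | (5R,6S,9S,10S,13S,11E)-6-acetoxylabda-7,11,14-triene-13,17-diol | C=C[C@](C)(O)/C=C/[C@@H]1C(CO)=C[C@H](OC(C)=O)[C@@H]2C(C)(C)CCC[C@@]12C | intermediate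
24 | (5R,6S,9S,10S,13S,11E)-6,17-diacetoxylabda-7,11,14-trien-13-ol (CNP0103498.1) | C=C[C@](C)(O)/C=C/[C@@H]1C(COC(C)=O)=C[C@H](OC(C)=O)[C@@H]2C(C)(C)CCC[C@@]12C | target

**Step count**

Total: 18 steps. Longest linear sequence: 12 steps (steps 1, 2, 5, 6, 7, 8, 9, 10, 15, 16, 17, 18).

**Steps most likely to fail**

1. Step 6 (Proposed new method). The chelated β,β-disubstituted enoyl imide may be too hindered for bond formation at C10 below the temperature at which the silyl dienol ether survives, or ring closure may take place outside the chelate and so without facial control. The fallback uses the known thermal, uncatalysed intramolecular Diels–Alder reaction of 2-silyloxy trienes. It sets out from 10 (made from 9 as in the first half of step 6 and isolated): toluene, 150–170 °C, sealed tube, BHT and a trace of Et3N. Without the chelate the auxiliary no longer directs the facial sense, but it turns the two facial series into diastereomers, 11 and the facial counterpart (R)-4-benzyl-3-[(5S,8S,9S,10S)-6,17-bis(tert-butyldimethylsilyloxy)-12,13,14,15,16-pentanorlabd-6-en-11-oyl]-1,3-oxazolidin-2-one F1. These would be separated by chromatography, the auxiliary then serving as a resolving group, and the route is rejoined at 11.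

2. Step 5. The tertiary cation may lose a proton (elimination back to alkenes), the acid-sensitive silyloxy diene may be desilylated or polymerised by TiCl4, or the chelated imide may be attacked as a Michael acceptor. The fallback builds the enone in two stages from 4. The same tert-alkylation with the simple and robust 2-(trimethylsilyloxy)propene (TiCl4, CH2Cl2, −78 °C) would give the methyl ketone (R)-4-benzyl-3-[(2E)-3,7,7-trimethyl-9-oxodec-2-enoyl]-1,3-oxazolidin-2-one F2. Regioselective enolisation of its methyl group (n-Bu2BOTf, i-Pr2NEt) and aldol addition to 5 would give the β-hydroxy ketone (R)-4-benzyl-3-[(2E)-12-(tert-butyldimethylsilyloxy)-11-hydroxy-3,7,7-trimethyl-9-oxododec-2-enoyl]-1,3-oxazolidin-2-one F3 (carbinol epimers). Dehydration (MsCl, Et3N) returns to 9.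

3. Step 8. Palladation of the bulky tert-butyldimethylsilyl enol ether may be slow enough for the free primary alcohol to be oxidised. During the methoxide treatment the γ-hydrogen on C9 may be removed (epimerisation or shift of the double bond to C8=C9), or the 11-alkoxide may fragment with loss of formaldehyde. The fallback moves the equilibration to a stage where C9–H is not activated and sets out from 12. Dilute HCl in wet THF (0 °C) would cleave only the silyl enol ether, and NaOMe/MeOH would then equilibrate C5 at the saturated ketone (5R,8R,9R,10S)-17-(tert-butyldimethylsilyloxy)-11-hydroxy-12,13,14,15,16-pentanorlabdan-6-one F4. Kinetic enolisation toward the C7 methylene group (LiN(i-Pr)2, excess; Me3SiCl) would give (5R,8S,9R,10S)-17-(tert-butyldimethylsilyloxy)-6,11-bis(trimethylsilyloxy)-12,13,14,15,16-pentanorlabd-6-ene F5. Its Saegusa oxidation (Pd(OAc)2, MeCN) and a mild acidic work-up return to 13.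

**Further compounds**
F1 | step 6 | (R)-4-benzyl-3-[(5S,8S,9S,10S)-6,17-bis(tert-butyldimethylsilyloxy)-12,13,14,15,16-pentanorlabd-6-en-11-oyl]-1,3-oxazolidin-2-one | O=C(N3C(=O)OC[C@H]3Cc4ccccc4)[C@H]1[C@@H](CO[Si](C)(C)C(C)(C)C)C=C(O[Si](C)(C)C(C)(C)C)[C@H]2C(C)(C)CCC[C@]12C
F2 | step 5 | (R)-4-benzyl-3-[(2E)-3,7,7-trimethyl-9-oxodec-2-enoyl]-1,3-oxazolidin-2-one | CC(=O)CC(C)(C)CCC/C(C)=C/C(=O)N1[C@H](Cc2ccccc2)COC1=O
F3 | step 5 | (R)-4-benzyl-3-[(2E)-12-(tert-butyldimethylsilyloxy)-11-hydroxy-3,7,7-trimethyl-9-oxododec-2-enoyl]-1,3-oxazolidin-2-one (carbinol epimers) | CC(C)(C)[Si](C)(C)OCC(O)CC(=O)CC(C)(C)CCC/C(C)=C/C(=O)N1[C@H](Cc2ccccc2)COC1=O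
F4 | step 8 | (5R,8R,9R,10S)-17-(tert-butyldimethylsilyloxy)-11-hydroxy-12,13,14,15,16-pentanorlabdan-6-one | OC[C@@H]1[C@H](CO[Si](C)(C)C(C)(C)C)CC(=O)[C@@H]2C(C)(C)CCC[C@@]12C
F5 | step 8 | (5R,8S,9R,10S)-17-(tert-butyldimethylsilyloxy)-6,11-bis(trimethylsilyloxy)-12,13,14,15,16-pentanorlabd-6-ene | C[Si](C)(C)OC[C@@H]1[C@H](CO[Si](C)(C)C(C)(C)C)C=C(O[Si](C)(C)C)[C@@H]2C(C)(C)CCC[C@@]12C
A1 | direct plan | 2,6-dimethyl-1,4-benzoquinone | CC1=CC(=O)C=C(C)C1=O
A2 | direct plan | 4-methylpenta-1,3-diene | C=CC=C(C)C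
A3 | direct plan | (4aS,8aR)-2,5,5,8a-tetramethyl-4a,5,8,8a-tetrahydronaphthalene-1,4-dione (cis-fused ene-dione adduct) | O=C1C(C)=CC(=O)[C@H]2C(C)(C)C=CC[C@@]12C
A4 | direct plan | (5R,6S,9R,10R)-6-(tert-butyldimethylsilyloxy)-11-[(1-phenyl-1H-tetrazol-5-yl)sulfonyl]-12,13,14,15,16-pentanorlabd-7-ene | C(S(=O)(=O)c1nnnn1-c1ccccc1)[C@@H]2C(C)=C[C@H](O[Si](C)(C)C(C)(C)C)[C@@H]3C(C)(C)CCC[C@@]23C
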